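Starting material, target and catalyst intermediate A add up to 99.4% in the last winter reading, so I need one number per flask, the target, and the balance gives the starting material.

common to all: starting material 0.40 M; free catalyst 5 mol%
- winter: second substrate 0.50 equiv; reagent 0.60 equiv; temperature 105 °C; run made earlier
- autumn: second substrate 2 equiv; reagent 0.60 equiv; temperature 116 °C; run made earlier
- dusk: second substrate 1 equiv; reagent 0.30 equiv; temperature 105 °C; run made earlier
- zeta: second substrate 1.00 equiv; reagent 0.600 equiv; temperature 100 °C; time 50 min
- eta: second substrate 1.00 equiv; reagent 0.600 equiv; temperature 110 °C; time 50 min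
- epsilon: second substrate 1.00 equiv; reagent 0.600 equiv; temperature 120 °C; time 50 min

| run | time / min | starting material / % | target / % | catalyst intermediate A / % |
|---|---|---|---|---|
| winter | 6.00 | 58.8 | 37.6 | 3.9 |
| winter | 12.0 | 46.7 | 49.4 | 4.4 |
| winter | 20.0 | 41.9 | 53.0 | 4.4 |
| winter | 25.0 | 40.8 | 54.7 | 4.9 |
| winter | 30.0 | 40.1 | 55.3 | 4.7 |
| winter | 40.0 | 39.6 | 55.5 | 4.3 |
| autumn | 2.50 | 68.1 | 28.6 | 2.7 |
| autumn | 5.00 | 54.3 | 42.1 | 3.5 |
| autumn | 10.0 | 46.6 | 48.9 | 4.3 |
| autumn | 12.0 | 45.9 | 48.6 | 5.3 |
| autumn | 15.0 | 46.6 | 49.3 | 5.1 |
| autumn | 20.0 | 46.0 | 49.2 | 4.9 |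
| dusk | 3.00 | 82.7 | 14.0 | 3.6 |
| dusk | 6.00 | 75.7 | 20.8 | 4.0 |
| dusk | 12.0 | 70.5 | 25.4 | 4.5 |
| dusk | 20.0 | 68.7 | 27.0 | 4.7 |
| dusk | 40.0 | 67.3 | 27.6 | 4.8 |

(each reading ± 0.3 percentage points)

1. which of these there is most of at the end, counted by the starting material in it, zeta (target / catalyst intermediate A / starting material)
2. which of these there is most of at the end, counted by the starting material in it, eta (target / catalyst intermediate A / starting material)
3. which of these there is most of at the end, counted by the starting material in it, epsilon (target / catalyst intermediate A / starting material)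
4. the largest of these amounts at the end, in percent of the starting material charged, zeta
5. the largest of these amounts at the end, in percent of the starting material charged, eta
6. the largest of these amounts at the end, in percent of the starting material charged, epsilon

Target levels off with starting material still present: winter stops at 55.5% with 39.6% unused, and dusk, with 0.30 equiv of reagent, stops at 27.6%. I therefore take reagent as the limiting reagent and define the shortfall W as reagent charged minus final target, both in percent of the starting material charged. As readings, W is 4.50% in winter, 2.40% in dusk and 10.8% in autumn. Autumn has the greatest W and the most second substrate, though it is also hotter, and I suppose second substrate competes with starting material for the free catalyst, and its path also uses reagent. Dusk has twice the second substrate of winter, yet a smaller W, and it ends with 67.3% of starting material against 39.6% in winter, which fits a competition.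

Let s be starting material, p target and a second substrate. If each path runs at a rate constant times reagent times a catalyst form, reagent cancels from the ratio, and dW/dp = a/(S·s). Here S is the selectivity factor, the advantage of starting material over second substrate in that competition. With a held at its charge, integration gives W = (a/S)·ln((s+p)/s). The readings give S = 9.73 for winter, 14.3 for dusk and 13.5 for autumn. Winter and dusk share 105 °C yet differ by 4.58, and autumn at 116 °C lies between them, so I see no temperature trend in these readings and carry the mean, 12.5.

W is the small thing, so I compute only that correction, with s+p = 95.1%. Taking p as the whole reagent charge gives W = 7.97%. Putting the corrected p back gives 6.33%, and once more gives 6.64%. My reckoning is thus target 53.4% and starting material 41.7% in zeta, eta and epsilon alike, though zeta is cooler than any run, so I hold it less firmly.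

The forecast differs: it gives target at 57.1% for zeta, target at 53.2% for eta and starting material at 49% for epsilon, holding that “a reagent-wasting path grows faster with temperature”.

The flasks give target as the largest amount, at 50.9% in zeta, 53.4% in eta and 54.0% in epsilon.

    starting material + free catalyst ⇌ catalyst intermediate A (K = 220 M⁻¹, k = 0.160 M⁻¹ s⁻¹, Ea = 65.0 kJ mol⁻¹, ΔH = 46.0 kJ mol⁻¹)
    reagent + catalyst intermediate A → free catalyst + target (k = 0.220 M⁻¹ s⁻¹, Ea = 83.0 kJ mol⁻¹)
    second substrate + free catalyst ⇌ catalyst intermediate B (K = 1.20 M⁻¹, k = 0.130 M⁻¹ s⁻¹, Ea = 54.0 kJ mol⁻¹, ΔH = −16.0 kJ mol⁻¹)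
    reagent + catalyst intermediate B → free catalyst + second product (k = 0.180 M⁻¹ s⁻¹, Ea = 60.0 kJ mol⁻¹)
    reagent ⇌ dormant form (K = 0.610, k = 5.10 × 10⁻⁴ s⁻¹, Ea = 126 kJ mol⁻¹, ΔH = −79.0 kJ mol⁻¹)
    (constants at 100 °C)

Eta and epsilon stand near my figure, while zeta falls 2.5 percentage points short of it and still holds 0.00488 M of dormant form at the end. A neighbouring flask is eta with 0.240 equiv of reagent. The same reckoning gives W = 2.33%, then 2.07%, so target 21.9%. That flask gives 22.6%, with second product at 1.43% of the starting material charged and starting material the largest at 72.5%.

All runs come from a simulation on assumed constants, and the scatter is random.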